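**Retrosynthetic overview**
- The last bond made is the aryl–CH2 bond at C8 of the chromene on ring B. It is formed by a blue-light nickel/photoredox cross-electrophile coupling of a ring B aryl bromide with a chiral C5 primary bromide; both stereocenters are already present in the partners.
- The C5 bromide comes from methyl (R)-glycidate (L-serine series) by bromide opening, MeMgBr addition and silylation/dehydration. The carbinol center is bought.
- The aryl bromide comes from (2S)-liquiritigenin, which brings C2 and rings A, C and B: 7-O-tert-allylation, 3'-bromination, 4'-O-propargylation.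
- One thermal step then moves the allyl unit to C8 (prenyl group) and builds the only new ring, the pyran ring of the chromene on ring B.

Assumption: (2S)-liquiritigenin and methyl (2R)-oxirane-2-carboxylate are bought enantiopure, and tert-butyl 2-methylbut-3-en-2-yl carbonate is a catalogue reagent.

**Step 1**
Reactants: 1 (2S)-liquiritigenin
Product: 2 (2S)-2-(4-hydroxyphenyl)-7-[(2-methylbut-3-en-2-yl)oxy]-2,3-dihydro-4H-chromen-4-one
Conditions: tert-butyl 2-methylbut-3-en-2-yl carbonate (1.1 equiv), Pd(PPh3)4 (3 mol%), 4 Å MS, THF, 0 °C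
Reagents that add atoms: tert-butyl 2-methylbut-3-en-2-yl carbonate (C=CC(C)(C)OC(=O)OC(C)(C)C)
Why: Tsuji–Trost O-allylation; the liberated tert-butoxide ionises only the more acidic 7-OH (vinylogous acid), and this phenoxide attacks the more substituted end of the π-allyl palladium under kinetic control, so the 4'-phenoxide that could open ring C never forms and C2 is untouched.

**Step 2**
Reactants: 2 (2S)-2-(4-hydroxyphenyl)-7-[(2-methylbut-3-en-2-yl)oxy]-2,3-dihydro-4H-chromen-4-one
Product: 3 (2S)-2-(3-bromo-4-hydroxyphenyl)-7-[(2-methylbut-3-en-2-yl)oxy]-2,3-dihydro-4H-chromen-4-one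
Conditions: NBS (1.0 equiv), i-Pr2NH (10 mol%), CH2Cl2, −40 → 0 °C, dark
Reagents that add atoms: N-bromosuccinimide (O=C1CCC(=O)N1Br)
Why: Amine-catalysed ortho-selective electrophilic bromination of a phenol (via the N-bromoamine); ring A has no free OH and its acyl group deactivates it, the monosubstituted vinyl group is inert at this temperature, and the two ortho positions of ring B are equivalent.

**Step 3**
Reactants: 3 (2S)-2-(3-bromo-4-hydroxyphenyl)-7-[(2-methylbut-3-en-2-yl)oxy]-2,3-dihydro-4H-chromen-4-one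
Product: 4 (2S)-2-{3-bromo-4-[(2-methylbut-3-yn-2-yl)oxy]phenyl}-7-[(2-methylbut-3-en-2-yl)oxy]-2,3-dihydro-4H-chromen-4-one
Conditions: 3-chloro-3-methylbut-1-yne (1.5 equiv), CuCl2·2H2O (1 mol%), DBU (1.3 equiv), MeCN, 0 °C, 3 h
Reagents that add atoms: 3-chloro-3-methylbut-1-yne (C#CC(C)(C)Cl)
Why: Copper-catalysed propargylic substitution (copper allenylidene) of a tertiary propargyl chloride by a phenoxide; low temperature and short time are chosen so that the 4'-phenoxide is alkylated before it can open ring C, keeping C2 as S.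

**Step 4**
Reactants: 4 (2S)-2-{3-bromo-4-[(2-methylbut-3-yn-2-yl)oxy]phenyl}-7-[(2-methylbut-3-en-2-yl)oxy]-2,3-dihydro-4H-chromen-4-one
Product: 6 (2S)-2-(8-bromo-2,2-dimethyl-2H-chromen-6-yl)-7-hydroxy-8-(3-methylbut-2-en-1-yl)-2,3-dihydro-4H-chromen-4-one, via prenylphenol propargyl ether 5 (not isolated)
Conditions: o-xylene (0.05 M), BHT (5 mol%), 145 °C, 18 h, argon
Reagents that add atoms: none
Why: Aromatic Claisen rearrangement of the tertiary allyl ether to C8 (the position between the two oxygens, as in angular pyranocoumarin formation), then propargyl Claisen rearrangement, 1,5-hydrogen shift and oxa-6π electrocyclisation at the only free ortho position of ring B; the medium is neutral, so C2 is not epimerised.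

**Step 5**
Reactants: 7 methyl (2R)-oxirane-2-carboxylate
Product: 9 (3S)-4-bromo-2-methylbutane-2,3-diol, via bromohydrin ester 8 (not isolated)
Conditions: MgBr2·OEt2 (1.1 equiv), Et2O, −20 °C, 1 h; then MeMgBr (3.0 equiv), THF, −78 → 0 °C; cold aq. NH4Cl
Reagents that add atoms: magnesium bromide diethyl etherate ([Mg+2].[Br-].[Br-].CCOCC); methylmagnesium bromide (C[Mg]Br)
Why: Lewis-acid-assisted bromide opening of the glycidate at C3 followed by double Grignard addition to the ester; no bond to the stereocenter is made or broken, so the bought configuration is kept (the descriptor changes from R to S only because CH2Br now outranks the former carbonyl carbon).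

**Step 6**
Reactants: 9 (3S)-4-bromo-2-methylbutane-2,3-diol
Product: 11 {[(2S)-1-bromo-3-methylbut-3-en-2-yl]oxy}(triethyl)silane, via silyl ether alcohol 10 (not isolated)
Conditions: Et3SiCl (1.1 equiv), pyridine (6 equiv), DMAP (5 mol%), CH2Cl2, 0 °C → rt; then SOCl2 (1.5 equiv), −20 → 0 °C
Reagents that add atoms: chlorotriethylsilane (CC[Si](Cl)(CC)CC)
Why: Selective silylation of the secondary OH, then dehydration of the tertiary alcohol through its chlorosulfite (pyridine-mediated elimination); the six methyl hydrogens are favoured over the single shielded hydrogen on the silyloxy carbon, giving the isopropenyl group without touching the stereocenter.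

**Step 7**
Reactants: 6 (2S)-2-(8-bromo-2,2-dimethyl-2H-chromen-6-yl)-7-hydroxy-8-(3-methylbut-2-en-1-yl)-2,3-dihydro-4H-chromen-4-one; 11 {[(2S)-1-bromo-3-methylbut-3-en-2-yl]oxy}(triethyl)silane
Product: 13 (2S)-7-hydroxy-2-{8-[(2R)-2-hydroxy-3-methylbut-3-en-1-yl]-2,2-dimethyl-2H-chromen-6-yl}-8-(3-methylbut-2-en-1-yl)-2,3-dihydro-4H-chromen-4-one, via silyl ether 12 (not isolated)
Conditions: 11 (2.0 equiv), [Ir(dF(CF3)ppy)2(dtbbpy)]PF6 (1 mol%), NiCl2·DME (15 mol%), dtbbpy (15 mol%), (Me3Si)3SiH (1.2 equiv), 2,6-lutidine (2 equiv), 1,2-dimethoxyethane (0.2 M), blue LEDs (450 nm), 25 °C; then 1 M aq. HCl, THF, 0 °C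
Reagents that add atoms: none
Why: Proposed new method: a silyl-radical-mediated nickel/photoredox cross-electrophile coupling run for the first time with a 2-silyloxy homoallylic primary bromide (11) and an ortho-alkoxy aryl bromide carrying a free phenol, a chromanone and further C=C bonds; the excited iridium photocatalyst oxidises bromide, the bromine atom takes H from (Me3Si)3SiH, the silyl radical abstracts Br from 11, the primary radical is trapped by the aryl nickel bromide formed from 6 and zerovalent nickel, and reductive elimination from trivalent nickel forms the aryl–CH2 bond; the bought stereocenter sits β to the radical and no bond to it is made or broken (S in 11 becomes R in 12 and 13 by priority change only), and the high nickel loading and concentration are chosen so that radical capture outruns the 1,2-vinyl shift of the homoallyl radical; the closest known reaction type is the silyl-radical-activated nickel/photoredox coupling of aryl bromides with unactivated alkyl bromides; the visible light is not absorbed by the flavanone, so C2 stays S, and the dilute acid then cleaves the triethylsilyl ether.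

**Compound list**
1 | (2S)-liquiritigenin, (2S)-7-hydroxy-2-(4-hydroxyphenyl)-2,3-dihydro-4H-chromen-4-one | Oc1ccc(cc1)[C@@H]2CC(=O)c3ccc(O)cc3O2 | starting material
2 | (2S)-2-(4-hydroxyphenyl)-7-[(2-methylbut-3-en-2-yl)oxy]-2,3-dihydro-4H-chromen-4-one | Oc1ccc(cc1)[C@@H]2CC(=O)c3ccc(OC(C)(C)C=C)cc3O2 | intermediate
3 | (2S)-2-(3-bromo-4-hydroxyphenyl)-7-[(2-methylbut-3-en-2-yl)oxy]-2,3-dihydro-4H-chromen-4-one | Oc1ccc(cc1Br)[C@@H]2CC(=O)c3ccc(OC(C)(C)C=C)cc3O2 | intermediate
4 | (2S)-2-{3-bromo-4-[(2-methylbut-3-yn-2-yl)oxy]phenyl}-7-[(2-methylbut-3-en-2-yl)oxy]-2,3-dihydro-4H-chromen-4-one | C#CC(C)(C)Oc1ccc(cc1Br)[C@@H]2CC(=O)c3ccc(OC(C)(C)C=C)cc3O2 | intermediate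
5 | (2S)-2-{3-bromo-4-[(2-methylbut-3-yn-2-yl)oxy]phenyl}-7-hydroxy-8-(3-methylbut-2-en-1-yl)-2,3-dihydro-4H-chromen-4-one | C#CC(C)(C)Oc1ccc(cc1Br)[C@@H]2CC(=O)c3ccc(O)c(CC=C(C)C)c3O2 | intermediate
6 | (2S)-2-(8-bromo-2,2-dimethyl-2H-chromen-6-yl)-7-hydroxy-8-(3-methylbut-2-en-1-yl)-2,3-dihydro-4H-chromen-4-one | Brc1cc([C@@H]2CC(=O)c3ccc(O)c(CC=C(C)C)c3O2)cc2c1OC(C)(C)C=C2 | intermediate
7 | methyl (2R)-oxirane-2-carboxylate, methyl (R)-glycidate | COC(=O)[C@H]1CO1 | starting material
8 | methyl (2S)-3-bromo-2-hydroxypropanoate (present as its bromomagnesium alkoxide) | COC(=O)[C@H](O)CBr | intermediate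
9 | (3S)-4-bromo-2-methylbutane-2,3-diol | CC(C)(O)[C@H](O)CBr | intermediate
10 | (3S)-4-bromo-2-methyl-3-[(triethylsilyl)oxy]butan-2-ol | CC(C)(O)[C@H](O[Si](CC)(CC)CC)CBr | intermediate
11 | {[(2S)-1-bromo-3-methylbut-3-en-2-yl]oxy}(triethyl)silane | C=C(C)[C@H](O[Si](CC)(CC)CC)CBr | intermediate
12 | (2S)-2-(2,2-dimethyl-8-{(2R)-3-methyl-2-[(triethylsilyl)oxy]but-3-en-1-yl}-2H-chromen-6-yl)-7-hydroxy-8-(3-methylbut-2-en-1-yl)-2,3-dihydro-4H-chromen-4-one | C=C(C)[C@H](O[Si](CC)(CC)CC)Cc1cc([C@@H]2CC(=O)c3ccc(O)c(CC=C(C)C)c3O2)cc2c1OC(C)(C)C=C2 | intermediate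
13 | (2S)-7-hydroxy-2-{8-[(2R)-2-hydroxy-3-methylbut-3-en-1-yl]-2,2-dimethyl-2H-chromen-6-yl}-8-(3-methylbut-2-en-1-yl)-2,3-dihydro-4H-chromen-4-one | C=C(C)[C@H](O)Cc1cc([C@@H]2CC(=O)c3ccc(O)c(CC=C(C)C)c3O2)cc2c1OC(C)(C)C=C2 | target

**Step count and risks**
Total step count: 7. Longest linear sequence: 5 (steps 1, 2, 3, 4 and 7, from 1 to 13).

Steps most likely to fail:

Step 7 (the proposed new coupling). The homoallyl radical from 11 may undergo a 1,2-vinyl shift before nickel captures it, giving the benzylic silyl ether isomer. The silyl radical may also add to the chromene double bond. The fallback uses known chemistry and forms the alkene only after the coupling. It sets out from 6 and from 10, which is isolated by working up step 6 before SOCl2 is added. The same nickel/photoredox conditions, now with an ordinary saturated primary bromide, give (2S)-7-hydroxy-2-{8-[(2R)-3-hydroxy-3-methyl-2-[(triethylsilyl)oxy]butyl]-2,2-dimethyl-2H-chromen-6-yl}-8-(3-methylbut-2-en-1-yl)-2,3-dihydro-4H-chromen-4-one F1. Dehydration of its tertiary alcohol with SOCl2 and pyridine in CH2Cl2 at −20 °C (the phenol chlorosulfite is hydrolysed on work-up) comes back to the route at 12, and the acid treatment of step 7 gives 13.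

Step 3. DBU forms the 4'-phenoxide, which can open ring C through a quinone methide and erode C2; the hindered ortho-bromophenol may also alkylate slowly. The fallback avoids a stoichiometric phenoxide and sets out from 3. A second palladium-catalysed O-allylation under the step 1 conditions gives (2S)-2-{3-bromo-4-[(2-methylbut-3-en-2-yl)oxy]phenyl}-7-[(2-methylbut-3-en-2-yl)oxy]-2,3-dihydro-4H-chromen-4-one F2. Heating in xylene at 130 °C (double aromatic Claisen rearrangement) gives (2S)-2-[3-bromo-4-hydroxy-5-(3-methylbut-2-en-1-yl)phenyl]-7-hydroxy-8-(3-methylbut-2-en-1-yl)-2,3-dihydro-4H-chromen-4-one F3. DDQ (1.05 equiv) in benzene then closes the chromene on the more electron-rich ring B phenol and comes back to the route at 6; selectivity over the acyl-conjugated ring A phenol is expected but not guaranteed.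

Step 1. Risks are partial reaction at 4'-OH, bis-allylation, or drift to the linear prenyl ether. The fallback sets out from 1. Copper-catalysed propargylation with 3-chloro-3-methylbut-1-yne, CuCl2·2H2O (1 mol%) and exactly 1.0 equiv DBU in MeCN at 0 °C (only the 7-OH is ionised) gives (2S)-2-(4-hydroxyphenyl)-7-[(2-methylbut-3-yn-2-yl)oxy]-2,3-dihydro-4H-chromen-4-one F4. Semi-hydrogenation with H2 (1 atm) over Pd on CaCO3 poisoned with Pb(OAc)2, with quinoline in EtOAc, comes back to the route at 2.

**Further compounds**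
F1 | step 7 | (2S)-7-hydroxy-2-{8-[(2R)-3-hydroxy-3-methyl-2-[(triethylsilyl)oxy]butyl]-2,2-dimethyl-2H-chromen-6-yl}-8-(3-methylbut-2-en-1-yl)-2,3-dihydro-4H-chromen-4-one | CC(C)(O)[C@H](O[Si](CC)(CC)CC)Cc1cc([C@@H]2CC(=O)c3ccc(O)c(CC=C(C)C)c3O2)cc2c1OC(C)(C)C=C2
F2 | step 3 | (2S)-2-{3-bromo-4-[(2-methylbut-3-en-2-yl)oxy]phenyl}-7-[(2-methylbut-3-en-2-yl)oxy]-2,3-dihydro-4H-chromen-4-one | C=CC(C)(C)Oc1ccc(cc1Br)[C@@H]2CC(=O)c3ccc(OC(C)(C)C=C)cc3O2
F3 | step 3 | (2S)-2-[3-bromo-4-hydroxy-5-(3-methylbut-2-en-1-yl)phenyl]-7-hydroxy-8-(3-methylbut-2-en-1-yl)-2,3-dihydro-4H-chromen-4-one | CC(C)=CCc1cc(cc(Br)c1O)[C@@H]2CC(=O)c3ccc(O)c(CC=C(C)C)c3O2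
F4 | step 1 | (2S)-2-(4-hydroxyphenyl)-7-[(2-methylbut-3-yn-2-yl)oxy]-2,3-dihydro-4H-chromen-4-one | Oc1ccc(cc1)[C@@H]2CC(=O)c3ccc(OC(C)(C)C#C)cc3O2
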